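**Retrosynthetic overview**
1. The C16–OH is installed last by exo-face hydroxylation of the C15 ketone enolate. Ring D comes from a C13–C16 bond made by palladium-catalysed oxidative cyclisation of the C15 ketone silyl enol ether onto C12=C13.
2. Rings B (δ-lactone) and C are made together in one pot from hydroxy aldehyde 8, methyl 3-oxopentanoate and butadiene: ester exchange (C7–O), intramolecular Knoevenagel (C8=C9), then Diels–Alder (C9–C11, C8–C14).
3. The C10 quaternary centre comes from two one-carbon electrophiles on the ring A enolate: CH2O first, then HC(OMe)3 anti to the C5 substituent.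
4. C5, the source of absolute configuration, comes from asymmetric conjugate addition of a MOM-oxymethyl zinc reagent to 4,4-dimethylcyclohexa-2,5-dienone.
5. Ring order: A (purchased) → B + C (one operation) → D.

Assumption 1: atom labels follow kaurane numbering (C1 ring A ketone, C2=C3, C4 CMe2, C5, C6 CH2OH carbon, C7 lactone C=O, C8, C9, C10 spiro carbon, C11–C14, C15 ring D ketone, C16 carbinol carbon, C17 its methyl, C20 OCH2); the target is 5R,8S,9S,10S,13R,16S.
Assumption 2: the ligand enantiomer in step 2 is assigned by analogy with diethylzinc additions to cyclohexenone; if the sense is reversed, the antipodal ligand is used.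

**Route**

Step 1
Reactants: 1 4,4-dimethylcyclohex-2-en-1-one
Product: 2 4,4-dimethylcyclohexa-2,5-dien-1-one
Conditions: IBX (2 equiv), DMSO/PhF, 70 °C
Reagents that add atoms: none
Why: IBX dehydrogenation of the saturated side of the ketone gives the symmetrical cross-conjugated dienone; no stereocentre is formed.

Step 2
Reactants: 2 4,4-dimethylcyclohexa-2,5-dien-1-one; 3 tributyl[(methoxymethoxy)methyl]stannane
Product: 5 (5S,6R)-6-(hydroxymethyl)-5-[(methoxymethoxy)methyl]-4,4-dimethylcyclohex-2-en-1-one, via zinc enolate 4 (not isolated)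
Conditions: 3, n-BuLi, THF, −78 °C; ZnCl2 (0.5 equiv), 0 °C; then 2, Cu(OTf)2 (2 mol %), (R)-BINOL bis[(S)-1-phenylethyl]amine phosphoramidite (4 mol %), PhMe, −30 °C; then CH2O (gas), −78 °C; aq NH4Cl
Reagents that add atoms: formaldehyde C=O; zinc dichloride Cl[Zn]Cl (zinc ends in intermediate 4 only)
Why: Proposed new method: a dialkylzinc carrying an α-alkoxy group is used in copper-catalysed asymmetric conjugate addition, on the reasoning that the small primary MOM-oxymethyl group transmetallates from zinc to the chiral phosphoramidite–copper complex and adds to one enantiotopic face of either enone of 2 as an ethyl group does (closest known reaction type: phosphoramidite/copper-catalysed dialkylzinc 1,4-addition to 4,4-disubstituted cyclohexadienones with aldol trapping of the zinc enolate), which sets C5 by ligand control, while the C6 configuration from the formaldehyde aldol is erased in step 3.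

Step 3
Reactants: 5 (5S,6R)-6-(hydroxymethyl)-5-[(methoxymethoxy)methyl]-4,4-dimethylcyclohex-2-en-1-one
Product: 6 (6R)-6-[(methoxymethoxy)methyl]-5,5-dimethyl-2-(trimethylsilyloxy)-1-[(trimethylsilyloxy)methyl]cyclohexa-1,3-diene
Conditions: TMSOTf (2.3 equiv), Et3N, CH2Cl2, 0 °C
Reagents that add atoms: trimethylsilyl trifluoromethanesulfonate C[Si](C)(C)OS(=O)(=O)C(F)(F)F
Why: Soft enolisation and O-silylation (silyl enol ether formation) at the only enolisable position gives the cross-conjugated silyl dienol ether, which planarises the ring carbon that becomes C10 and masks the β-hydroxy ketone against retro-aldol and E1cB loss.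

Step 4
Reactants: 6 (6R)-6-[(methoxymethoxy)methyl]-5,5-dimethyl-2-(trimethylsilyloxy)-1-[(trimethylsilyloxy)methyl]cyclohexa-1,3-diene
Product: 8 (1S,6R)-1-(hydroxymethyl)-6-[(methoxymethoxy)methyl]-5,5-dimethyl-2-oxocyclohex-3-ene-1-carbaldehyde, via keto acetal 7 (not isolated)
Conditions: HC(OMe)3, TMSOTf (10 mol %), CH2Cl2, −78 °C; then 1 M HCl, THF, 0 °C
Reagents that add atoms: trimethyl orthoformate COC(OC)OC; water O
Why: Mukaiyama-type alkylation of the silyl enol ether by the dimethoxycarbenium ion occurs anti to the neighbouring CH2OMOM group, so the formyl carbon (C9) enters trans to C6 and the CH2OH (C20) ends cis to it, fixing the quaternary centre C10; dilute acid then hydrolyses the acetal and the silyl ether but not the MOM ether.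

Step 5
Reactants: 8 (1S,6R)-1-(hydroxymethyl)-6-[(methoxymethoxy)methyl]-5,5-dimethyl-2-oxocyclohex-3-ene-1-carbaldehyde; 9 methyl 3-oxopentanoate; 10 buta-1,3-diene
Product: 13 (5R,8S,9S,10S)-6-(methoxymethoxy)-1,15-dioxo-6,7:13,16-diseco-kaura-2,12-dien-7,20-olide [cis-fused cyclohexene δ-lactone spiro-linked at C10 to the ring A enone; propanoyl on C8], via keto ester aldehyde 11 (not isolated), via unsaturated spirolactone 12 (not isolated)
Conditions: 9 (1.2 equiv), DMAP (10 mol %), 4 Å MS, PhMe, 110 °C; then 10 (10 equiv), ZnCl2 (1.2 equiv), sealed tube, 60 °C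
Reagents that add atoms: none
Why: A domino of β-keto ester exchange, intramolecular Knoevenagel condensation onto the non-enolisable aldehyde (ring B) and Diels–Alder reaction of the ZnCl2-chelated alkylidene 1,3-dicarbonyl 12 with butadiene (ring C), in which the diene adds to the face of C8=C9 turned away from C5 (CH2OMOM next to the gem-dimethyl group) and towards the flat C1 carbonyl, so that C9 and C8 are set together in one suprafacial event.

Step 6
Reactants: 13 (5R,8S,9S,10S)-6-(methoxymethoxy)-1,15-dioxo-6,7:13,16-diseco-kaura-2,12-dien-7,20-olide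
Product: 15 (5R,8S,9S,10S,13S)-6-(methoxymethoxy)-1,15-dioxo-6,7-seco-kaura-2,11-dien-7,20-olide (mixture of C16 epimers), via silyl enol ether 14 (not isolated)
Conditions: LiN(SiMe3)2, TMSCl, THF, −78 °C; then Pd(OAc)2 (10 mol %), O2 (1 atm), DMSO, 45 °C
Reagents that add atoms: chlorotrimethylsilane C[Si](C)(C)Cl (silicon ends in intermediate 14 only)
Why: C16 is the only enolisable position, and palladium-catalysed oxidative cyclisation of the silyl enol ether onto the ring alkene (Saegusa-type cycloalkenylation) adds the palladium enolate syn across C12=C13 in the 5-exo sense to form C16–C13 (ring D), with the bridgehead C13 fixed by the tether to C8 and β-hydride elimination leaving C11=C12.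

Step 7
Reactants: 15 (5R,8S,9S,10S,13S)-6-(methoxymethoxy)-1,15-dioxo-6,7-seco-kaura-2,11-dien-7,20-olide
Product: 16 (5R,8S,9S,10S,13R)-6-(methoxymethoxy)-1,15-dioxo-6,7-seco-kaur-2-en-7,20-olide (mixture of C16 epimers)
Conditions: H2 (1 atm), RhCl(PPh3)3 (5 mol %), PhH/EtOH, rt
Reagents that add atoms: none
Why: Homogeneous hydrogenation with RhCl(PPh3)3 reduces the strained cis-disubstituted C11=C12 alkene faster than the conjugated ring A alkene, whose β-carbon is neopentyl; no stereocentre is formed.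

Step 8
Reactants: 16 (5R,8S,9S,10S,13R)-6-(methoxymethoxy)-1,15-dioxo-6,7-seco-kaur-2-en-7,20-olide
Product: 18 (5R,8S,9S,10S,13R,16S)-16-hydroxy-6-(methoxymethoxy)-1,15-dioxo-6,7-seco-kaur-2-en-7,20-olide, via potassium enolate 17 (not isolated)
Conditions: KN(SiMe3)2, THF, −78 °C; then 3-phenyl-2-(phenylsulfonyl)oxaziridine, −78 °C; aq NH4Cl
Reagents that add atoms: 3-phenyl-2-(phenylsulfonyl)oxaziridine O=S(=O)(c1ccccc1)N1OC1c1ccccc1; potassium bis(trimethylsilyl)amide C[Si](C)(C)[N-][Si](C)(C)C.[K+] (potassium ends in intermediate 17 only)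
Why: Davis enolate hydroxylation, in which C16–H is the only acidic C–H and the oxaziridine attacks the planar C15–C16 enolate from the exo face (the side of the one-carbon bridge C14, away from the C11–C12 bridge), giving the tertiary alcohol with exo hydroxyl (16S).

Step 9
Reactants: 18 (5R,8S,9S,10S,13R,16S)-16-hydroxy-6-(methoxymethoxy)-1,15-dioxo-6,7-seco-kaur-2-en-7,20-olide
Product: 19 (5R,8S,9S,10S,13R,16S)-6,16-dihydroxy-1,15-dioxo-6,7-seco-kaur-2-en-7,20-olide (target, CNP0530135.1)
Conditions: ZnBr2, n-PrSH, CH2Cl2, 0 °C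
Reagents that add atoms: none
Why: Lewis acid/thiol cleavage of the MOM acetal (ZnBr2 activates the acetal and propanethiol captures the methoxymethyl cation) frees the primary alcohol without touching the lactone, the enone or the tertiary α-ketol; no stereocentre is affected.

**Compound list**
1 | 4,4-dimethylcyclohex-2-en-1-one | CC1(C)CCC(=O)C=C1 | starting material
2 | 4,4-dimethylcyclohexa-2,5-dien-1-one | CC1(C)C=CC(=O)C=C1 | intermediate
3 | tributyl[(methoxymethoxy)methyl]stannane | CCCC[Sn](CCCC)(CCCC)COCOC | starting material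
4 | {[(3S)-3-[(methoxymethoxy)methyl]-4,4-dimethylcyclohexa-1,5-dien-1-yl]oxy}[(methoxymethoxy)methyl]zinc (zinc enolate) | CC1(C)C=CC(O[Zn]COCOC)=C[C@@H]1COCOC | intermediate (not isolated)
5 | (5S,6R)-6-(hydroxymethyl)-5-[(methoxymethoxy)methyl]-4,4-dimethylcyclohex-2-en-1-one (trans; the 6-epimer serves equally) | CC1(C)C=CC(=O)[C@@H](CO)[C@@H]1COCOC | intermediate
6 | (6R)-6-[(methoxymethoxy)methyl]-5,5-dimethyl-2-(trimethylsilyloxy)-1-[(trimethylsilyloxy)methyl]cyclohexa-1,3-diene | CC1(C)C=CC(O[Si](C)(C)C)=C(CO[Si](C)(C)C)[C@@H]1COCOC | intermediate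
7 | (5R,6S)-6-(dimethoxymethyl)-5-[(methoxymethoxy)methyl]-4,4-dimethyl-6-[(trimethylsilyloxy)methyl]cyclohex-2-en-1-one (keto acetal) | CC1(C)C=CC(=O)[C@](C(OC)OC)(CO[Si](C)(C)C)[C@@H]1COCOC | intermediate (not isolated)
8 | (1S,6R)-1-(hydroxymethyl)-6-[(methoxymethoxy)methyl]-5,5-dimethyl-2-oxocyclohex-3-ene-1-carbaldehyde | CC1(C)C=CC(=O)[C@](C=O)(CO)[C@@H]1COCOC | intermediate
9 | methyl 3-oxopentanoate | CCC(=O)CC(=O)OC | starting material
10 | buta-1,3-diene | C=CC=C | starting material
11 | [(1S,6R)-1-formyl-6-[(methoxymethoxy)methyl]-5,5-dimethyl-2-oxocyclohex-3-en-1-yl]methyl 3-oxopentanoate (keto ester aldehyde) | CC1(C)C=CC(=O)[C@](C=O)(COC(=O)CC(=O)CC)[C@@H]1COCOC | intermediate (not isolated)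
12 | (6S,11R)-11-[(methoxymethoxy)methyl]-10,10-dimethyl-4-propanoyl-2-oxaspiro[5.5]undeca-4,8-diene-3,7-dione (unsaturated spirolactone; 5R,10S in kaurane numbering) | CC1(C)C=CC(=O)[C@]2(COC(=O)C(C(=O)CC)=C2)[C@@H]1COCOC | intermediate (not isolated)
13 | (5R,8S,9S,10S)-6-(methoxymethoxy)-1,15-dioxo-6,7:13,16-diseco-kaura-2,12-dien-7,20-olide | CC1(C)C=CC(=O)[C@]2(COC(=O)[C@@]3(C(=O)CC)CC=CC[C@H]32)[C@@H]1COCOC | intermediate
14 | 15-O-trimethylsilyl enol ether (C15=C16) of 13 | CC1(C)C=CC(=O)[C@]2(COC(=O)[C@@]3(C(O[Si](C)(C)C)=CC)CC=CC[C@H]32)[C@@H]1COCOC | intermediate (not isolated)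
15 | (5R,8S,9S,10S,13S)-6-(methoxymethoxy)-1,15-dioxo-6,7-seco-kaura-2,11-dien-7,20-olide (C16 epimers) | CC1(C)C=CC(=O)[C@]2(COC(=O)[C@@]34C[C@@H](C=C[C@H]32)C(C)C4=O)[C@@H]1COCOC | intermediate
16 | (5R,8S,9S,10S,13R)-6-(methoxymethoxy)-1,15-dioxo-6,7-seco-kaur-2-en-7,20-olide (C16 epimers) | CC1(C)C=CC(=O)[C@]2(COC(=O)[C@@]34C[C@@H](CC[C@H]32)C(C)C4=O)[C@@H]1COCOC | intermediate
17 | potassium C15–C16 enolate of 16 | CC1(C)C=CC(=O)[C@]2(COC(=O)[C@@]34C[C@@H](CC[C@H]32)C(C)=C4[O-])[C@@H]1COCOC.[K+] | intermediate (not isolated)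
18 | (5R,8S,9S,10S,13R,16S)-16-hydroxy-6-(methoxymethoxy)-1,15-dioxo-6,7-seco-kaur-2-en-7,20-olide | CC1(C)C=CC(=O)[C@]2(COC(=O)[C@@]34C[C@@H](CC[C@H]32)[C@](C)(O)C4=O)[C@@H]1COCOC | intermediate
19 | (5R,8S,9S,10S,13R,16S)-6,16-dihydroxy-1,15-dioxo-6,7-seco-kaur-2-en-7,20-olide | CC1(C)C=CC(=O)[C@]2(COC(=O)[C@@]34C[C@@H](CC[C@H]32)[C@](C)(O)C4=O)[C@@H]1CO | target

**Totals**
Total step count: 9. Longest linear sequence: 9 steps (1 → 19); compounds 3, 9 and 10 are purchased.

**Steps most likely to fail, with fallbacks**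

Risk at step 2. The α-alkoxymethyl group may transfer slowly from zinc or with low enantioselectivity, especially with lithium salts present. The fallback sets out from 2 and uses only known reaction types. Rhodium-catalysed asymmetric 1,4-addition of potassium vinyltrifluoroborate ([Rh(cod)Cl]2, the BINAP enantiomer that delivers 5R, aqueous dioxane) gives (5R)-5-ethenyl-4,4-dimethylcyclohex-2-en-1-one F1. Ozonolysis at −78 °C with Me2S work-up, in which the isolated vinyl group reacts before the electron-poor enone, gives (1S)-2,2-dimethyl-5-oxocyclohex-3-ene-1-carbaldehyde F2. NaBH(OAc)3 reduces only the aldehyde to (5S)-5-(hydroxymethyl)-4,4-dimethylcyclohex-2-en-1-one F3. MOMCl with iPr2NEt gives (5S)-5-[(methoxymethoxy)methyl]-4,4-dimethylcyclohex-2-en-1-one F4. LiN(iPr)2 followed by CH2O (the ketone can enolise only at C6) comes back to the route at 5.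

Risk at step 5. The dienophile 12 is flanked by the quaternary C10 and may react slowly or with poor facial selectivity, and hydroxy aldehyde 8 may lose formaldehyde on heating with DMAP. The fallback sets out from 8 and replaces the cycloaddition by a stepwise radical annulation. Ester exchange with 9 and Knoevenagel closure are stopped at spirolactone 12, which is isolated. Copper-catalysed conjugate addition of but-3-enylmagnesium bromide (CuBr·SMe2, TMSCl, THF, −78 °C; attack anti to C5) gives (5R,6S,11R)-5-(but-3-en-1-yl)-11-[(methoxymethoxy)methyl]-10,10-dimethyl-4-propanoyl-2-oxaspiro[5.5]undec-8-ene-3,7-dione F5. Oxidative radical cyclisation with Mn(OAc)3 and Cu(OAc)2 in AcOH closes ring C by 6-endo attack of the C8 radical on the terminal alkene and the copper salt removes a hydrogen from C12; this comes back to the route at 13. The weak points of this fallback are 5-exo competition, the ring-fusion geometry (cis is expected from the short tether but not certain) and alkene regiochemistry.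

Risk at step 6. The palladium enolate of the ethyl ketone can lose a β-hydrogen from C17 to give a vinyl ketone instead of cyclising, and 6-endo closure would give the bicyclo[2.2.2] isomer. The fallback sets out from 8 and brings C17 in later. The domino of step 5 is run with 2,2,6-trimethyl-4H-1,3-dioxin-4-one (xylene, 130 °C, then 10 and ZnCl2) in place of 9, giving (5R,8S,9S,10S)-6-(methoxymethoxy)-1,15-dioxo-17-nor-6,7:13,16-diseco-kaura-2,12-dien-7,20-olide F6. Its 15-O-trimethylsilyl enol ether F7 (not isolated) has no β-hydrogen on the enol side, and Pd(OAc)2/O2 cyclises it to (5R,8S,9S,10S,13R)-6-(methoxymethoxy)-1,15-dioxo-17-nor-6,7-seco-kaura-2,11-dien-7,20-olide F8. Hydrogenation with RhCl(PPh3)3 gives (5R,8S,9S,10S,13R)-6-(methoxymethoxy)-1,15-dioxo-17-nor-6,7-seco-kaur-2-en-7,20-olide F9. LiN(SiMe3)2 followed by MeI methylates C16 and comes back to the route at 16; either C16 epimer serves because step 8 planarises C16.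

**Further compounds**
F1 | step 2 | (5R)-5-ethenyl-4,4-dimethylcyclohex-2-en-1-one | CC1(C)C=CC(=O)C[C@@H]1C=C
F2 | step 2 | (1S)-2,2-dimethyl-5-oxocyclohex-3-ene-1-carbaldehyde | CC1(C)C=CC(=O)C[C@@H]1C=O
F3 | step 2 | (5S)-5-(hydroxymethyl)-4,4-dimethylcyclohex-2-en-1-one | CC1(C)C=CC(=O)C[C@@H]1CO
F4 | step 2 | (5S)-5-[(methoxymethoxy)methyl]-4,4-dimethylcyclohex-2-en-1-one | CC1(C)C=CC(=O)C[C@@H]1COCOC
F5 | step 5 | (5R,6S,11R)-5-(but-3-en-1-yl)-11-[(methoxymethoxy)methyl]-10,10-dimethyl-4-propanoyl-2-oxaspiro[5.5]undec-8-ene-3,7-dione (C4 epimers) | CC1(C)C=CC(=O)[C@]2(COC(=O)C(C(=O)CC)[C@H]2CCC=C)[C@@H]1COCOC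
F6 | step 6 | (5R,8S,9S,10S)-6-(methoxymethoxy)-1,15-dioxo-17-nor-6,7:13,16-diseco-kaura-2,12-dien-7,20-olide | CC1(C)C=CC(=O)[C@]2(COC(=O)[C@@]3(C(C)=O)CC=CC[C@H]32)[C@@H]1COCOC
F7 | step 6 | 15-O-trimethylsilyl enol ether (C15=C16) of F6 | CC1(C)C=CC(=O)[C@]2(COC(=O)[C@@]3(C(=C)O[Si](C)(C)C)CC=CC[C@H]32)[C@@H]1COCOC
F8 | step 6 | (5R,8S,9S,10S,13R)-6-(methoxymethoxy)-1,15-dioxo-17-nor-6,7-seco-kaura-2,11-dien-7,20-olide | CC1(C)C=CC(=O)[C@]2(COC(=O)[C@@]34C[C@@H](C=C[C@H]32)CC4=O)[C@@H]1COCOC
F9 | step 6 | (5R,8S,9S,10S,13R)-6-(methoxymethoxy)-1,15-dioxo-17-nor-6,7-seco-kaur-2-en-7,20-olide | CC1(C)C=CC(=O)[C@]2(COC(=O)[C@@]34C[C@@H](CC[C@H]32)CC4=O)[C@@H]1COCOC
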